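**Plan**

Numbering used here (elemanolide): ring C5–C10; C10 is quaternary (CH3, vinyl C1=C2); C9–OAng; C8–O(lactone); C7; C6–OH; C5 bears C4(=C3H2)–C15HO; the lactone is C11(=C13H2)–C12(=O).
The C7–C8 bond is shared by the cyclohexane and the γ-lactone and lies between two carbinol carbons, C6 and C9; C6–OH is also γ to the C15 aldehyde. The retrosynthesis removes the angelate, opens the lactone C12–O8 bond, then cuts C6–C7 and C8–C9 together.
This leaves aldehyde 10 (C9HO; C6 held with O15 as a 2-methoxyoxolane on C5) and the open-chain bis-nucleophile 14 (a silyl dienol ether nucleophilic at C8 that becomes an allylsilane nucleophilic at C7).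
Forward: Wittig, esterification and Ireland–Claisen rearrangement join C5–C10; allylic oxidation and two reductions give 10; the annulation closes the cyclohexane; lactonization, angeloylation and acetal hydrolysis finish.
Stereochemistry: C5/C10 from the enantioselective Claisen step; C8/C9 from the aldol stage (anti, Felkin); C6 from the obligatory cis-fusion to the temporary oxolane; C7 from the chair closure.

Key step: step 9

Assumption: the γ-hydroxy enal drawn for the target and its five-membered cyclic hemiacetal are tautomers; the open form is taken as the isolated one.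
Assumption: the (R,R)-bromoborane is taken to give 6 as drawn; if the sense of induction is the opposite, the (S,S)-reagent is used.

**Route**

Step 1
Reactants: 1 ethyl 2-(triphenyl-λ5-phosphanylidene)propanoate; 2 1,4-dioxane-2,5-diol (glycolaldehyde dimer)
Product: 3 ethyl (E)-4-hydroxy-2-methylbut-2-enoate
Conditions: CH2Cl2, 40 °C
Reagents that add atoms: none
Why: Wittig olefination of glycolaldehyde (released from its dimer) with the stabilized ylide should give the E-enoate, the ester group ending trans to CH2OH.

Step 2
Reactants: 3 ethyl (E)-4-hydroxy-2-methylbut-2-enoate; 4 3-methylbut-3-enoic acid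
Product: 5 ethyl (E)-2-methyl-4-[(3-methylbut-3-enoyl)oxy]but-2-enoate
Conditions: DCC, DMAP (5 mol %), CH2Cl2, 0 °C
Reagents that add atoms: none
Why: Steglich esterification joins the two Claisen partners, low temperature and little DMAP keeping the β,γ-unsaturated acid out of conjugation.

Step 3
Reactants: 5 ethyl (E)-2-methyl-4-[(3-methylbut-3-enoyl)oxy]but-2-enoate
Product: 6 (2S,3S)-3-(ethoxycarbonyl)-3-methyl-2-(prop-1-en-2-yl)pent-4-enoic acid
Conditions: (4R,5R)-2-bromo-1,3-bis{[3,5-bis(trifluoromethyl)phenyl]sulfonyl}-4,5-diphenyl-1,3,2-diazaborolidine (1.1 equiv), Et3N, toluene/hexane, −78 → 4 °C; aqueous work-up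
Reagents that add atoms: none
Why: Enantioselective Ireland–Claisen rearrangement of the chiral boron ester enolate through a chair transition state should create the C5–C10 bond, the (E)-allyl ester together with the E(O)-enolate fixing the relative configuration (quaternary C10, tertiary C5) and the C2-symmetric controller the absolute one.

Step 4
Reactants: 6 (2S,3S)-3-(ethoxycarbonyl)-3-methyl-2-(prop-1-en-2-yl)pent-4-enoic acid
Product: 7 ethyl (2S)-2-methyl-2-[(3S)-4-methylidene-2-oxooxolan-3-yl]but-3-enoate
Conditions: SeO2 (0.3 equiv), tBuOOH, CH2Cl2, rt; then TsOH (cat.)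
Reagents that add atoms: tert-butyl hydroperoxide, CC(C)(C)OO (oxygen carried over by SeO2)
Why: SeO2-mediated allylic hydroxylation (ene reaction then [2,3]-shift) takes the methyl of the isopropenyl group (the vinyl group has no allylic hydrogen and the allylic methine is hindered), and the resulting allylic alcohol closes onto the acid as the five-membered lactone without touching C5 or C10.

Step 5
Reactants: 7 ethyl (2S)-2-methyl-2-[(3S)-4-methylidene-2-oxooxolan-3-yl]but-3-enoate
Product: 9 ethyl (2S)-2-[(3S)-2-methoxy-4-methylideneoxolan-3-yl]-2-methylbut-3-enoate (anomer mixture), via lactol 8 (not isolated)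
Conditions: iBu2AlH (1.1 equiv), CH2Cl2, −78 °C; then MeOH, PPTS, rt
Reagents that add atoms: methanol, CO
Why: iBu2AlH reduces the lactone before the neopentyl ester and acid-catalysed acetalization then locks the lactol as its methyl acetal, which masks C6 and ties O6 to C15.

Step 6
Reactants: 9 ethyl (2S)-2-[(3S)-2-methoxy-4-methylideneoxolan-3-yl]-2-methylbut-3-enoate
Product: 10 (2S)-2-[(3S)-2-methoxy-4-methylideneoxolan-3-yl]-2-methylbut-3-enal
Conditions: iBu2AlH (1.2 equiv), CH2Cl2, −78 °C; aqueous potassium sodium tartrate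
Reagents that add atoms: none
Why: Partial reduction of the hindered α-quaternary ester stops at the aldehyde because the tetrahedral aluminate survives at −78 °C, the acetal being inert.

Step 7
Reactants: 11 ethyl 2-[(trimethylsilyl)methyl]prop-2-enoate; 12 (Z)-1,4-bis[(tert-butyldimethylsilyl)oxy]but-2-ene
Product: 13 ethyl (Z)-4-[(tert-butyldimethylsilyl)oxy]-2-[(trimethylsilyl)methyl]but-2-enoate (CH2OTBS trans to the ester)
Conditions: second-generation Hoveyda–Grubbs catalyst (5 mol %), CH2Cl2, 40 °C
Reagents that add atoms: none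
Why: Olefin cross-metathesis of the 1,1-disubstituted acrylate with the symmetrical ether should give the trisubstituted enoate with CH2OTBS trans to the ester (thermodynamic geometry).

Step 8
Reactants: 13 ethyl (Z)-4-[(tert-butyldimethylsilyl)oxy]-2-[(trimethylsilyl)methyl]but-2-enoate
Product: 14 (3E)-1,4-bis[(tert-butyldimethylsilyl)oxy]-1-ethoxy-2-[(trimethylsilyl)methyl]buta-1,3-diene (ketene acetal geometry not defined)
Conditions: LiN(iPr)2, THF, −78 °C; TBSCl, DMPU, −78 → 0 °C; used crude
Reagents that add atoms: tert-butyldimethylsilyl chloride, CC(C)(C)[Si](C)(C)Cl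
Why: γ-Deprotonation of the enoate and O-silylation give the silyl dienol ether, allylic strain with the α-CH2SiMe3 group turning the γ-silyloxy group outward so that the new C7=C8 bond is E.

Step 9
Reactants: 10 (2S)-2-[(3S)-2-methoxy-4-methylideneoxolan-3-yl]-2-methylbut-3-enal; 14 (3E)-1,4-bis[(tert-butyldimethylsilyl)oxy]-1-ethoxy-2-[(trimethylsilyl)methyl]buta-1,3-diene
Product: 16 ethyl 2-[6-(tert-butyldimethylsilyloxy)-4-ethenyl-5-hydroxy-4-methyl-3-methylideneoctahydro-1-benzofuran-7-yl]prop-2-enoate (cis-fused; all stereocentres as in 21), via vinylogous aldol adduct 15 (not isolated)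
Conditions: BF3·OEt2 (2.5 equiv), 2,6-di-tert-butyl-4-methylpyridine, CH2Cl2, −78 °C, then −78 → −20 °C; aq. NaHCO3
Reagents that add atoms: none
Why: Proposed new method: BF3 activates the only free carbonyl (the C9 aldehyde) and the γ-carbon C8 of 14 adds in a vinylogous Mukaiyama aldol reaction to give 15, a 2-(silylmethyl)enoate, whose C7 attacks on warming the five-membered oxocarbenium ion released from the methyl acetal (intramolecular Hosomi–Sakurai reaction with loss of Me3Si), closing the cyclohexane and leaving the exocyclic methylene ester. The closest known reaction types are the vinylogous Mukaiyama aldol addition of 2-silyloxyfurans, the cyclization of 2-(silylmethyl)acrylates onto acetals and the tandem double allylation of 1,4-dicarbonyl compounds to cyclohexane-1,4-diols; joining the two stages in one flask with an open-chain bis-silyl reagent is new. The carbocycle closes in a 6-exo-trig mode at the C6=O+ carbon, and exo also with respect to the allylsilane double bond. C8/C9 should come out anti (open transition state with the (E)-γ-silyloxy dienolate, by analogy with (E)-vinylketene acetals) and C9 in the Felkin sense (attack anti to the oxolane-bearing C5, vinyl as the small flank); C6 is forced cis to C4 because O6 and C4 are held in the oxolane, and C7 places the acrylate equatorial and trans to OTBS in a chair closure. The step needs aldehyde-before-acetal reactivity (BF3 at −78 °C should leave the methyl acetal intact until warming) and γ- over α-attack of the dienolate (secured by the α-CH2SiMe3 group).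

Step 10
Reactants: 16 ethyl 2-[6-(tert-butyldimethylsilyloxy)-4-ethenyl-5-hydroxy-4-methyl-3-methylideneoctahydro-1-benzofuran-7-yl]prop-2-enoate
Product: 17 the corresponding 2-hydroxy compound (C15 hemiacetal, anomer mixture)
Conditions: SeO2 (0.5 equiv), tBuOOH, CH2Cl2, 0 °C → rt
Reagents that add atoms: tert-butyl hydroperoxide, CC(C)(C)OO (oxygen carried over by SeO2)
Why: SeO2 allylic oxidation of the cyclic methallyl-type ether attacks the CH2 that is both allylic and α to oxygen and gives the hemiacetal, the electron-poor acrylate and the vinyl group (no allylic hydrogen) being left alone.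

Step 11
Reactants: 17 C15 hemiacetal
Product: 18 9-hydroxy-8,12-lactone whose O6 and C15 form a 2-methoxyoxolane (C15 methyl acetal, anomer mixture; stereocentres as in 21)
Conditions: TsOH·H2O (10 mol %), MeOH, rt; then toluene, 40 °C
Reagents that add atoms: methanol, CO
Why: Acidic methanol converts the hemiacetal into its methyl acetal (Fischer-type acetalization) and removes the silyl group, after which the γ-hydroxy ester lactonizes at O8, the only oxygen that can reach C12 (O6 is in the acetal, O9 is trans-1,3 to the side chain on C7).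

Step 12
Reactants: 18 9-hydroxy-8,12-lactone C15 methyl acetal; 19 angelic acid ((Z)-2-methylbut-2-enoic acid)
Product: 20 9-O-angeloyl-8,12-lactone C15 methyl acetal
Conditions: 19, 2,4,6-trichlorobenzoyl chloride, Et3N, toluene, rt; then 18, 80 °C
Reagents that add atoms: none
Why: Acylation through the preformed mixed anhydride (Yamaguchi-type esterification without DMAP) should transfer the angeloyl group to the hindered alcohol with retention of the Z geometry.

Step 13
Reactants: 20 9-O-angeloyl-8,12-lactone C15 methyl acetal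
Product: 21 target (9-O-angeloyl-6-hydroxy-15-oxoelema-1,3,11(13)-trien-8,12-olide, configured as in the given SMILES)
Conditions: PPTS, acetone/H2O (4:1), rt
Reagents that add atoms: water, O
Why: Mild acid hydrolysis of the allylic methyl acetal gives the hemiacetal, which opens to the conjugated γ-hydroxy enal of the target without translactonization.

**Compound list**

1 | ethyl 2-(triphenyl-λ5-phosphanylidene)propanoate | CCOC(=O)C(C)=P(c1ccccc1)(c1ccccc1)c1ccccc1 | starting material
2 | 1,4-dioxane-2,5-diol (glycolaldehyde dimer) | OC1COC(O)CO1 | starting material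
3 | ethyl (E)-4-hydroxy-2-methylbut-2-enoate | CCOC(=O)/C(C)=C/CO | intermediate
4 | 3-methylbut-3-enoic acid | C=C(C)CC(=O)O | starting material
5 | ethyl (E)-2-methyl-4-[(3-methylbut-3-enoyl)oxy]but-2-enoate | CCOC(=O)/C(C)=C/COC(=O)CC(C)=C | intermediate
6 | (2S,3S)-3-(ethoxycarbonyl)-3-methyl-2-(prop-1-en-2-yl)pent-4-enoic acid | C=C[C@](C)(C(=O)OCC)[C@H](C(C)=C)C(=O)O | intermediate
7 | ethyl (2S)-2-methyl-2-[(3S)-4-methylidene-2-oxooxolan-3-yl]but-3-enoate | C=C[C@](C)(C(=O)OCC)[C@@H]1C(=C)COC1=O | intermediate
8 | ethyl (2S)-2-[(3S)-2-hydroxy-4-methylideneoxolan-3-yl]-2-methylbut-3-enoate (lactol, anomer mixture) | C=C[C@](C)(C(=O)OCC)[C@@H]1C(=C)COC1O | intermediate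
9 | ethyl (2S)-2-[(3S)-2-methoxy-4-methylideneoxolan-3-yl]-2-methylbut-3-enoate (anomer mixture) | C=C[C@](C)(C(=O)OCC)[C@@H]1C(=C)COC1OC | intermediate
10 | (2S)-2-[(3S)-2-methoxy-4-methylideneoxolan-3-yl]-2-methylbut-3-enal (anomer mixture) | C=C[C@](C)(C=O)[C@@H]1C(=C)COC1OC | intermediate
11 | ethyl 2-[(trimethylsilyl)methyl]prop-2-enoate | C=C(C[Si](C)(C)C)C(=O)OCC | starting material
12 | (Z)-1,4-bis[(tert-butyldimethylsilyl)oxy]but-2-ene | CC(C)(C)[Si](C)(C)OC/C=C\CO[Si](C)(C)C(C)(C)C | starting material
13 | ethyl (Z)-4-[(tert-butyldimethylsilyl)oxy]-2-[(trimethylsilyl)methyl]but-2-enoate | CCOC(=O)/C(C[Si](C)(C)C)=C/CO[Si](C)(C)C(C)(C)C | intermediate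
14 | (3E)-1,4-bis[(tert-butyldimethylsilyl)oxy]-1-ethoxy-2-[(trimethylsilyl)methyl]buta-1,3-diene | CCOC(O[Si](C)(C)C(C)(C)C)=C(C[Si](C)(C)C)/C=C/O[Si](C)(C)C(C)(C)C | intermediate
15 | ethyl (Z)-4-[(tert-butyldimethylsilyl)oxy]-5-hydroxy-6-[(3S)-2-methoxy-4-methylideneoxolan-3-yl]-6-methyl-2-[(trimethylsilyl)methyl]octa-2,7-dienoate (C8/C9 anti, configured as in 16) | C=C[C@@](C)([C@@H]1C(=C)COC1OC)[C@H](O)[C@H](O[Si](C)(C)C(C)(C)C)/C=C(\C[Si](C)(C)C)C(=O)OCC | intermediate
16 | ethyl 2-[6-(tert-butyldimethylsilyloxy)-4-ethenyl-5-hydroxy-4-methyl-3-methylideneoctahydro-1-benzofuran-7-yl]prop-2-enoate (stereocentres as in 21) | C=C[C@]1(C)[C@H](O)[C@H](O[Si](C)(C)C(C)(C)C)[C@@H](C(=C)C(=O)OCC)[C@H]2OCC(=C)[C@@H]12 | intermediate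
17 | ethyl 2-[6-(tert-butyldimethylsilyloxy)-4-ethenyl-2,5-dihydroxy-4-methyl-3-methylideneoctahydro-1-benzofuran-7-yl]prop-2-enoate (hemiacetal, anomer mixture) | C=C[C@]1(C)[C@H](O)[C@H](O[Si](C)(C)C(C)(C)C)[C@@H](C(=C)C(=O)OCC)[C@H]2OC(O)C(=C)[C@@H]12 | intermediate
18 | 9-hydroxy-8,12-lactone with O6–C15 methyl acetal (2-methoxyoxolane cis-fused at C5–C6; anomer mixture) | C=C[C@]1(C)[C@H](O)[C@@H]2OC(=O)C(=C)[C@H]2[C@H]3OC(OC)C(=C)[C@@H]13 | intermediate
19 | angelic acid, (Z)-2-methylbut-2-enoic acid | C/C=C(/C)C(=O)O | starting material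
20 | 9-O-angeloyl-8,12-lactone with O6–C15 methyl acetal (anomer mixture) | C=C[C@]1(C)[C@H](OC(=O)/C(C)=C\C)[C@@H]2OC(=O)C(=C)[C@H]2[C@H]3OC(OC)C(=C)[C@@H]13 | intermediate
21 | 9-O-angeloyl-6-hydroxy-15-oxoelema-1,3,11(13)-trien-8,12-olide | C=C[C@]1(C)[C@H](OC(=O)/C(C)=C\C)[C@@H]2OC(=O)C(=C)[C@H]2[C@@H](O)[C@H]1C(=C)C=O | target

**Step count**

Total: 13 steps. Longest linear sequence: 11 steps (steps 1–6 and 9–13); steps 7–8 make the second fragment.

**Steps most likely to fail**

Step 9. The aldol stage may show poor facial selectivity at C9 (methyl against vinyl flank). The oxocarbenium ion may also be diverted, by capture through the C9 oxygen or by proton loss towards a furan, before the allylsilane closes the ring. Fallback, from 10 back to 16, with the two bonds made in separate known reactions: reagent-controlled anti-hydroxyallylation of 10 with (E)-3-(1,3,2-dioxaborinan-2-yl)allyl-bis(isopinocampheyl)borane and NaOH/H2O2 work-up should give the anti-diol 5-[(3S)-2-methoxy-4-methylideneoxolan-3-yl]-5-methylhepta-1,6-diene-3,4-diol F1. Selective silylation of its less hindered allylic hydroxyl (TBSCl, imidazole) gives the mono-silyl ether F2. Cross-metathesis of F2 with 11 (second-generation Hoveyda–Grubbs catalyst) gives 15, which is isolated and cyclized with Me3SiOTf and 2,6-di-tert-butyl-4-methylpyridine in CH2Cl2 at −78 → −20 °C to 16.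

Step 10. Oxidation may occur at the wrong allylic site, or the hemiacetal may be over-oxidized to a lactone. Fallback, from 16 to 21, with the oxidation moved to the end and run by hydride abstraction instead of an ene reaction: acid treatment of 16 (TsOH, wet toluene) removes the silyl group and closes the lactone to give the 9-hydroxy-8,12-lactone cyclic ether F3. Angeloylation as in step 12 gives the 9-O-angeloyl cyclic ether F4. Oxidative opening of the cyclic methallyl-type ether of F4 with DDQ in CH2Cl2/H2O (hydride abstraction at C15, then hydrolysis) should give 21 directly.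

Step 12. Acylation of the hindered axial alcohol next to the quaternary carbon may be slow, and the angeloyl donor may isomerize from Z to E. Fallback, from 18 to 20, building the angelate on the molecule: esterification of 18 with 2-[bis(2,2,2-trifluoroethoxy)phosphoryl]propanoic acid (DCC, DMAP) gives the phosphonopropanoate F5. Z-selective Still–Gennari olefination of F5 with acetaldehyde (KN(SiMe3)2, 18-crown-6, THF, −78 °C) gives 20.

**Further compounds**

F1 | step 9 | 5-[(3S)-2-methoxy-4-methylideneoxolan-3-yl]-5-methylhepta-1,6-diene-3,4-diol (anti-diol, configured as in 15) | C=C[C@@](C)([C@@H]1C(=C)COC1OC)[C@H](O)[C@H](O)C=C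
F2 | step 9 | 3-O-(tert-butyldimethylsilyl) ether of F1 | C=C[C@@](C)([C@@H]1C(=C)COC1OC)[C@H](O)[C@H](O[Si](C)(C)C(C)(C)C)C=C
F3 | step 10 | 9-hydroxy-8,12-lactone with O6–C15H2 cyclic ether (3-methylideneoxolane) | C=C[C@]1(C)[C@H](O)[C@@H]2OC(=O)C(=C)[C@H]2[C@H]3OCC(=C)[C@@H]13
F4 | step 10 | 9-O-angeloyl-8,12-lactone with O6–C15H2 cyclic ether | C=C[C@]1(C)[C@H](OC(=O)/C(C)=C\C)[C@@H]2OC(=O)C(=C)[C@H]2[C@H]3OCC(=C)[C@@H]13
F5 | step 12 | 9-O-{2-[bis(2,2,2-trifluoroethoxy)phosphoryl]propanoyl} derivative of 18 | C=C[C@]1(C)[C@H](OC(=O)C(C)P(=O)(OCC(F)(F)F)OCC(F)(F)F)[C@@H]2OC(=O)C(=C)[C@H]2[C@H]3OC(OC)C(=C)[C@@H]13
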